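Atom labels follow thymol numbering: C7 is the benzylic CH2O on the ring, C8 the oxirane carbon bound to the arene, C9 the oxirane CH2 and C10 the CH2O ester. The route rests on disconnecting the two saturated ester C–O bonds (O7 and O10) and the O–C9 oxirane bond back to an achiral 2-arylglycerol. Because C8 carries two CH2O arms, these are enantiotopic in tetraol 8, so one lipase-mediated transfer from vinyl (R)-2-methylbutanoate installs both 2-methylbutanoates and fixes C8. The precursor is the O-allyl phenol bearing a free benzylic alcohol and a C(OH)(CH2OH)2 group. Oxirane closure, deallylation and angeloylation finish the synthesis.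

Key step: step 7

Assumption: the arm a given lipase acylates cannot be read from the structure, so Burkholderia cepacia lipase is taken as the enzyme that selects the pro-R CH2OH of 8; the sense is to be confirmed on epoxide 14.

Step 1
Reactants: 1 methyl 4-bromo-3-hydroxybenzoate
Product: 2 methyl 4-bromo-3-(prop-2-en-1-yloxy)benzoate
Conditions: allyl bromide (1.2 equiv), K2CO3 (1.5 equiv), DMF, rt
Reagents that add atoms: allyl bromide, C=CCBr
Why: Williamson ether synthesis, in which K2CO3 deprotonates only the phenol and the phenoxide displaces bromide (SN2) while the methyl ester and the aryl bromide are inert.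

Step 2
Reactants: 2 methyl 4-bromo-3-(prop-2-en-1-yloxy)benzoate
Product: 3 [4-bromo-3-(prop-2-en-1-yloxy)phenyl]methanol
Conditions: i-Bu2AlH (2.5 equiv), CH2Cl2, −78 → 0 °C; aq. potassium sodium tartrate
Reagents that add atoms: none
Why: Hydride reduction of the benzoate with excess i-Bu2AlH should stop at the benzylic alcohol and touch neither the aryl bromide nor the allyl ether at low temperature.

Step 3
Reactants: 3 [4-bromo-3-(prop-2-en-1-yloxy)phenyl]methanol
Product: 4 {[4-bromo-3-(prop-2-en-1-yloxy)phenyl]methoxy}(tert-butyl)dimethylsilane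
Conditions: TBSCl (1.2 equiv), imidazole (2 equiv), DMF, rt
Reagents that add atoms: tert-butyldimethylsilyl chloride (TBSCl), CC(C)(C)[Si](C)(C)Cl
Why: Imidazole-promoted silylation of the primary alcohol removes the only acidic proton before lithiation, and the TBS ether is stable to n-BuLi at −78 °C.

Step 4
Reactants: 4 {[4-bromo-3-(prop-2-en-1-yloxy)phenyl]methoxy}(tert-butyl)dimethylsilane; 5 2,2-dimethyl-1,3-dioxan-5-one
Product: 7 5-[4-({[tert-butyl(dimethyl)silyl]oxy}methyl)-2-(prop-2-en-1-yloxy)phenyl]-2,2-dimethyl-1,3-dioxan-5-ol, via aryllithium 6 (not isolated)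
Conditions: n-BuLi (1.05 equiv), THF, −78 °C, 20 min; then 5 (1.3 equiv), −78 → −40 °C; aq. NH4Cl
Reagents that add atoms: none
Why: Bromine–lithium exchange at −78 °C is much faster than deprotonation or carbolithiation of the allyl ether, and the aryllithium then adds 1,2 to the ketone; the carbinol carbon bears two identical ring CH2O arms, so no stereocentre arises.

Step 5
Reactants: 7 5-[4-({[tert-butyl(dimethyl)silyl]oxy}methyl)-2-(prop-2-en-1-yloxy)phenyl]-2,2-dimethyl-1,3-dioxan-5-ol
Product: 8 2-[4-(hydroxymethyl)-2-(prop-2-en-1-yloxy)phenyl]propane-1,2,3-triol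
Conditions: AcOH/THF/H2O (3:1:1), 40 °C; evaporate with toluene
Reagents that add atoms: none
Why: Aqueous acetic acid hydrolyses the isopropylidene acetal and the primary TBS ether in one operation, while the tertiary benzylic alcohol, flanked by two electron-withdrawing CH2O groups, should not ionise and the allyl aryl ether is acid-stable.

Step 6
Reactants: 9 (R)-2-methylbutanoic acid
Product: 10 ethenyl (2R)-2-methylbutanoate (vinyl (R)-2-methylbutanoate)
Conditions: vinyl acetate (solvent), Pd(OAc)2 (2 mol %), KOH (5 mol %), rt; distil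
Reagents that add atoms: vinyl acetate, C=COC(C)=O
Why: Pd(OAc)2-catalysed transvinylation (vinyl interchange) exchanges only the carboxyl O–H for O–vinyl at room temperature, so the α-stereocentre of 9 is not touched.

Step 7
Reactants: 8 2-[4-(hydroxymethyl)-2-(prop-2-en-1-yloxy)phenyl]propane-1,2,3-triol; 10 ethenyl (2R)-2-methylbutanoate
Product: 12 (2R)-2,3-dihydroxy-2-[4-({[(2R)-2-methylbutanoyl]oxy}methyl)-2-(prop-2-en-1-yloxy)phenyl]propyl (2R)-2-methylbutanoate, via C7 monoester 11 (not isolated)
Conditions: immobilised Burkholderia cepacia lipase (Amano lipase PS), 10 (6 equiv), dry t-BuOMe/THF (3:1), 35 °C, stop when 11 is consumed; filter, concentrate below 30 °C, rapid chromatography on neutral silica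
Reagents that add atoms: none
Why: The active-site serine is acylated by 10 with loss of vinyl alcohol, which tautomerises to acetaldehyde and makes each transfer irreversible; the acyl-enzyme passes the (R)-2-methylbutanoyl group first to the unhindered benzylic O7 (giving 11) and then to one CH2OH on C8. The closest known reaction type is the lipase-catalysed desymmetrising acylation of prochiral 2-substituted propane-1,3-diols and 2-substituted glycerols with vinyl esters. No ring is formed. The new stereocentre C8 is set by the chiral active site (catalyst control), which should accept only the pro-R hydroxymethyl arm (C10); because the acyl groups are already enantiopure, the minor C8 epimer is a diastereomer, and it is the one that further acylation to the triester removes faster. The step needs chemoselectivity for primary over tertiary hydroxyl, secured because lipases do not acylate tertiary alcohols or aryl ethers, and mono-acylation within the diol, secured by the slow second transfer of an α-branched acyl group to a neopentyl-type alcohol. Acyl migration among O10, O8 and O9, which would scramble C8, should be slow for the α-branched ester under neutral, anhydrous handling.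

Step 8
Reactants: 12 (2R)-2,3-dihydroxy-2-[4-({[(2R)-2-methylbutanoyl]oxy}methyl)-2-(prop-2-en-1-yloxy)phenyl]propyl (2R)-2-methylbutanoate
Product: 14 [(2R)-2-[4-({[(2R)-2-methylbutanoyl]oxy}methyl)-2-(prop-2-en-1-yloxy)phenyl]oxiran-2-yl]methyl (2R)-2-methylbutanoate, via primary tosylate 13 (not isolated)
Conditions: TsCl (1.3 equiv), Et3N (2 equiv), Me3N·HCl (10 mol %), CH2Cl2, 0 °C; then DBU (3 equiv), 0 °C → rt
Reagents that add atoms: none
Why: Sulfonylation occurs only at the primary C9 hydroxyl because the tertiary one is too hindered, and DBU then triggers an intramolecular Williamson closure (3-exo-tet) of O8 onto C9 with loss of tosylate; no bond to C8 is broken, so its configuration is carried over (13 is labelled S only through a priority change), and once C9 is sulfonylated acyl migration can no longer scramble C8.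

Step 9
Reactants: 14 [(2R)-2-[4-({[(2R)-2-methylbutanoyl]oxy}methyl)-2-(prop-2-en-1-yloxy)phenyl]oxiran-2-yl]methyl (2R)-2-methylbutanoate
Product: 15 [(2R)-2-[2-hydroxy-4-({[(2R)-2-methylbutanoyl]oxy}methyl)phenyl]oxiran-2-yl]methyl (2R)-2-methylbutanoate
Conditions: Pd(PPh3)4 (5 mol %), morpholine (2 equiv), THF, rt, 1 h; short silica plug, used at once
Reagents that add atoms: none
Why: Tsuji–Trost-type deallylation, in which zerovalent palladium ionises the allyl aryl ether to a π-allyl complex that morpholine captures irreversibly, while the alkyl esters and the non-allylic oxirane are not substrates at room temperature and the weakly basic amine leaves the phenol protonated.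

Step 10
Reactants: 15 [(2R)-2-[2-hydroxy-4-({[(2R)-2-methylbutanoyl]oxy}methyl)phenyl]oxiran-2-yl]methyl (2R)-2-methylbutanoate; 16 angelic acid ((2Z)-2-methylbut-2-enoic acid)
Product: 18 5-({[(2R)-2-methylbutanoyl]oxy}methyl)-2-[(2R)-2-({[(2R)-2-methylbutanoyl]oxy}methyl)oxiran-2-yl]phenyl (2Z)-2-methylbut-2-enoate (CNP0166772.1), via angelic 2,4,6-trichlorobenzoic anhydride 17 (not isolated)
Conditions: 16 (2 equiv), 2,4,6-Cl3C6H2COCl (2 equiv), Et3N (2 equiv), toluene, rt, 1 h; then 15, Et3N (2 equiv), 0 °C → rt
Reagents that add atoms: none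
Why: Yamaguchi-type acylation, in which the phenol attacks the unhindered angeloyl carbonyl of mixed anhydride 17; with no nucleophilic catalyst, acid chloride or heating the (Z)-olefin should not isomerise to the tiglate and the oxirane should stay closed.

Compound list
1 | methyl 4-bromo-3-hydroxybenzoate | COC(=O)c1ccc(Br)c(O)c1 | starting material
2 | methyl 4-bromo-3-(prop-2-en-1-yloxy)benzoate | COC(=O)c1ccc(Br)c(OCC=C)c1 | intermediate
3 | [4-bromo-3-(prop-2-en-1-yloxy)phenyl]methanol | OCc1ccc(Br)c(OCC=C)c1 | intermediate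
4 | {[4-bromo-3-(prop-2-en-1-yloxy)phenyl]methoxy}(tert-butyl)dimethylsilane | C=CCOc1cc(CO[Si](C)(C)C(C)(C)C)ccc1Br | intermediate
5 | 2,2-dimethyl-1,3-dioxan-5-one (acetonide of 1,3-dihydroxyacetone) | CC1(C)OCC(=O)CO1 | starting material
6 | [4-({[tert-butyl(dimethyl)silyl]oxy}methyl)-2-(prop-2-en-1-yloxy)phenyl]lithium (formed in the flask) | [Li]c1ccc(CO[Si](C)(C)C(C)(C)C)cc1OCC=C | intermediate
7 | 5-[4-({[tert-butyl(dimethyl)silyl]oxy}methyl)-2-(prop-2-en-1-yloxy)phenyl]-2,2-dimethyl-1,3-dioxan-5-ol | C=CCOc1cc(CO[Si](C)(C)C(C)(C)C)ccc1C1(O)COC(C)(C)OC1 | intermediate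
8 | 2-[4-(hydroxymethyl)-2-(prop-2-en-1-yloxy)phenyl]propane-1,2,3-triol (achiral, prochiral at C8) | C=CCOc1cc(CO)ccc1C(O)(CO)CO | intermediate
9 | (R)-2-methylbutanoic acid | CC[C@@H](C)C(=O)O | starting material
10 | ethenyl (2R)-2-methylbutanoate | C=COC(=O)[C@H](C)CC | intermediate
11 | [4-(1,2,3-trihydroxypropan-2-yl)-3-(prop-2-en-1-yloxy)phenyl]methyl (2R)-2-methylbutanoate (C7 monoester, formed in the flask) | C=CCOc1cc(COC(=O)[C@H](C)CC)ccc1C(O)(CO)CO | intermediate
12 | (2R)-2,3-dihydroxy-2-[4-({[(2R)-2-methylbutanoyl]oxy}methyl)-2-(prop-2-en-1-yloxy)phenyl]propyl (2R)-2-methylbutanoate | C=CCOc1cc(COC(=O)[C@H](C)CC)ccc1[C@](O)(COC(=O)[C@H](C)CC)CO | intermediate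
13 | (2S)-2-hydroxy-2-[4-({[(2R)-2-methylbutanoyl]oxy}methyl)-2-(prop-2-en-1-yloxy)phenyl]-3-[(4-methylbenzenesulfonyl)oxy]propyl (2R)-2-methylbutanoate (formed in the flask) | C=CCOc1cc(COC(=O)[C@H](C)CC)ccc1[C@](O)(COC(=O)[C@H](C)CC)COS(=O)(=O)c1ccc(C)cc1 | intermediate
14 | [(2R)-2-[4-({[(2R)-2-methylbutanoyl]oxy}methyl)-2-(prop-2-en-1-yloxy)phenyl]oxiran-2-yl]methyl (2R)-2-methylbutanoate | C=CCOc1cc(COC(=O)[C@H](C)CC)ccc1[C@]1(COC(=O)[C@H](C)CC)CO1 | intermediate
15 | [(2R)-2-[2-hydroxy-4-({[(2R)-2-methylbutanoyl]oxy}methyl)phenyl]oxiran-2-yl]methyl (2R)-2-methylbutanoate | Oc1cc(COC(=O)[C@H](C)CC)ccc1[C@]1(COC(=O)[C@H](C)CC)CO1 | intermediate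
16 | angelic acid, (2Z)-2-methylbut-2-enoic acid | C/C=C(/C)C(=O)O | starting material
17 | (2Z)-2-methylbut-2-enoic 2,4,6-trichlorobenzoic anhydride (formed in the flask) | C/C=C(/C)C(=O)OC(=O)c1c(Cl)cc(Cl)cc1Cl | intermediate
18 | 5-({[(2R)-2-methylbutanoyl]oxy}methyl)-2-[(2R)-2-({[(2R)-2-methylbutanoyl]oxy}methyl)oxiran-2-yl]phenyl (2Z)-2-methylbut-2-enoate | C/C=C(/C)C(=O)Oc1cc(COC(=O)[C@H](C)CC)ccc1[C@]1(COC(=O)[C@H](C)CC)CO1 | target

Total step count: 10.
Longest linear sequence: 9 steps (1 → 18 through steps 1–5 and 7–10); step 6 is a one-step side branch.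

Steps most likely to fail

Step 7. The enzyme may acylate the wrong CH2OH arm or discriminate poorly between the two. Acylation may also run on to the triester, or the acyl group may migrate during isolation and erode C8. The fallback sets C8 by reagent-controlled epoxidation instead and sets out from 4. Lithiation as in step 4 (aryllithium 6) and acylation with N-methoxy-N-methyl-2-[(tert-butyldimethylsilyl)oxy]acetamide should give the silyloxymethyl aryl ketone F1. Wittig methylenation with Ph3P=CH2 in THF should give the 2-arylallyl silyl ether F2, and n-Bu4NF should free both alcohols to give the allylic/benzylic diol F3. Sharpless asymmetric epoxidation (Ti(OiPr)4, L-(+)-diethyl tartrate, t-BuOOH, 4 Å molecular sieves, CH2Cl2, −20 °C) is directed by the allylic hydroxyl, leaves the O-allyl group alone and should deliver the (S)-epoxy diol F4. Esterification of both primary hydroxyls with 9 (EDC·HCl, cat. DMAP, CH2Cl2, 0 °C) comes back to the route at 14; the change of descriptor from S to R reflects only the new priority of the acylated arm.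

Step 9. The liberated ortho-phenol may attack the neighbouring oxirane, either by cyclisation onto C9 or by quinone-methide-type ionisation at C8, during the reaction or the isolation. The fallback avoids the free phenol by hydrostannolytic deallylation and sets out from 14. Pd(PPh3)4 (cat.) with n-Bu3SnH in CH2Cl2 should give propene and the tributylstannyl aryl ether F5. This is acylated in the same flask with mixed anhydride 17 and comes back to the route at 18.

Step 4. The enolisable ketone may transfer a proton to the aryllithium instead of accepting it, or the ortho-allyloxy aryllithium may cyclise if the temperature drifts upward. The fallback builds the glycerol unit from a non-enolisable electrophile and sets out from 4. Lithiation (6), transmetalation with MgBr2·OEt2 and addition to diethyl oxomalonate should give the aryl hydroxymalonate F6. LiAlH4 in THF at 0 °C should reduce both esters to the triol silyl ether F7. The aqueous acetic acid of step 5 then removes the silyl group and comes back to the route at 8.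

Further compounds
F1 | step 7 | 2-{[tert-butyl(dimethyl)silyl]oxy}-1-[4-({[tert-butyl(dimethyl)silyl]oxy}methyl)-2-(prop-2-en-1-yloxy)phenyl]ethan-1-one | C=CCOc1cc(CO[Si](C)(C)C(C)(C)C)ccc1C(=O)CO[Si](C)(C)C(C)(C)C
F2 | step 7 | tert-butyl({2-[4-({[tert-butyl(dimethyl)silyl]oxy}methyl)-2-(prop-2-en-1-yloxy)phenyl]prop-2-en-1-yl}oxy)dimethylsilane | C=CCOc1cc(CO[Si](C)(C)C(C)(C)C)ccc1C(=C)CO[Si](C)(C)C(C)(C)C
F3 | step 7 | 2-[4-(hydroxymethyl)-2-(prop-2-en-1-yloxy)phenyl]prop-2-en-1-ol | C=CCOc1cc(CO)ccc1C(=C)CO
F4 | step 7 | [(2S)-2-[4-(hydroxymethyl)-2-(prop-2-en-1-yloxy)phenyl]oxiran-2-yl]methanol | C=CCOc1cc(CO)ccc1[C@]1(CO)CO1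
F5 | step 9 | [(2R)-2-[4-({[(2R)-2-methylbutanoyl]oxy}methyl)-2-[(tributylstannyl)oxy]phenyl]oxiran-2-yl]methyl (2R)-2-methylbutanoate | CCCC[Sn](CCCC)(CCCC)Oc1cc(COC(=O)[C@H](C)CC)ccc1[C@]1(COC(=O)[C@H](C)CC)CO1
F6 | step 4 | diethyl 2-[4-({[tert-butyl(dimethyl)silyl]oxy}methyl)-2-(prop-2-en-1-yloxy)phenyl]-2-hydroxypropanedioate | CCOC(=O)C(O)(C(=O)OCC)c1ccc(CO[Si](C)(C)C(C)(C)C)cc1OCC=C
F7 | step 4 | 2-[4-({[tert-butyl(dimethyl)silyl]oxy}methyl)-2-(prop-2-en-1-yloxy)phenyl]propane-1,2,3-triol | C=CCOc1cc(CO[Si](C)(C)C(C)(C)C)ccc1C(O)(CO)CO
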